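**Retrosynthetic overview**
- Rings of the target: A (trioxygenated benzene), B (pyranone), C (furan), D (phenol ring), E (gem-dimethyl dihydropyran).
- Ring C is opened at the bond between the ring D oxygen and the old coumarin C4. This gives a 2'-hydroxy-3-arylcoumarin, which is closed again by dehydrogenation, the way plants are thought to take such precursors to coumestans.
- Ring B is opened into an o-hydroxybenzaldehyde and 6-hydroxybenzofuran-2(3H)-one (Knoevenagel condensation, then the lactone moves from ring D to ring A). Rings B and C are closed in one flask.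
- Ring E is opened into isoprene and symmetrical 2,6-dihydroxy-4-methoxybenzaldehyde (prenyl cation C-alkylation, then closure by the one flanking phenol, as a prenylphenol cyclises in nature). That aldehyde comes from its trimethyl ether.
- Order of ring formation: E, then B, then C.

Assumption: the target has no stereocentre and no stereogenic double bond, so there is no enantiomer to control; 6-hydroxybenzofuran-2(3H)-one is taken as a catalogue compound.

**Route**

Step 1
Reactants: 1 2,4,6-trimethoxybenzaldehyde
Product: 2 2,6-dihydroxy-4-methoxybenzaldehyde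
Conditions: AlCl3 (4–5 equiv), CH2Cl2, 0 °C to reflux; then ice-water
Reagents that add atoms: none
Why: Chelation-controlled Lewis acid ether cleavage, in which aluminium held at the aldehyde oxygen delivers chloride only to the two ortho O-methyl groups and leaves the para methyl ether; no stereocentre is formed.

Step 2
Reactants: 2 2,6-dihydroxy-4-methoxybenzaldehyde; 3 isoprene (2-methylbuta-1,3-diene)
Product: 5 7-hydroxy-5-methoxy-2,2-dimethylchromane-8-carbaldehyde, via C-prenyl aldehyde 4 (not isolated)
Conditions: isoprene (1.1 equiv), 85% H3PO4, xylene, sealed tube, 35 °C then 60 °C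
Reagents that add atoms: none
Why: Acid-catalysed chromanylation of a phenol with isoprene: Friedel–Crafts C-prenylation at C3 (C3 and C5 are equivalent), then Markovnikov addition of the only flanking phenol (the other neighbour is OMe) to the protonated prenyl olefin, so one regioisomer and no stereocentre.

Step 3
Reactants: 5 7-hydroxy-5-methoxy-2,2-dimethylchromane-8-carbaldehyde; 6 6-hydroxybenzofuran-2(3H)-one
Product: 9 CNP0304440.0 (ring-E-fused 9-hydroxy-3-methoxycoumestan), via isoaurone 7 (not isolated), via arylcoumarin 8 (not isolated)
Conditions: Et3N (1.5 equiv), 1,4-dioxane, 90 °C; then AcOH (3 equiv), DDQ (1.2 equiv), 60 °C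
Reagents that add atoms: none
Why: Proposed new method: the acidic lactone CH2 of 6 condenses with 5 (Knoevenagel) to isoaurone 7, whose neighbouring phenoxide opens the five-membered aryl lactone and recloses it as the conjugated six-membered one to give 2'-hydroxy-3-arylcoumarin 8 (closest known type: salicylaldehyde plus benzofuran-2(3H)-one giving 3-(2-hydroxyphenyl)coumarins), and DDQ then closes ring C by reversible oxa-Michael addition of the freed 2'-OH to C4, hydride abstraction from the resulting benzylic oxygen-bearing C–H and loss of the lactone α-proton (closest known type: DDQ dehydrogenative cyclisation of 2'-hydroxy-3-arylcoumarins to coumestans, which copies the plant closure of the 2'-OH onto C4); what is new is running both stages in one flask on unprotected phenols, with AcOH added to protonate Et3N before the quinone goes in, and no stereocentre is formed.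

**Compound list**

1 | 2,4,6-trimethoxybenzaldehyde | COc1cc(OC)c(C=O)c(OC)c1 | starting material
2 | 2,6-dihydroxy-4-methoxybenzaldehyde | COc1cc(O)c(C=O)c(O)c1 | intermediate
3 | isoprene (2-methylbuta-1,3-diene) | C=CC(C)=C | starting material
4 | 2,6-dihydroxy-4-methoxy-3-(3-methylbut-2-en-1-yl)benzaldehyde (not isolated) | COc1cc(O)c(C=O)c(O)c1CC=C(C)C | intermediate
5 | 7-hydroxy-5-methoxy-2,2-dimethyl-3,4-dihydro-2H-chromene-8-carbaldehyde | COc1cc(O)c(C=O)c2OC(C)(C)CCc12 | intermediate
6 | 6-hydroxybenzofuran-2(3H)-one | O=C1Cc2ccc(O)cc2O1 | starting material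
7 | (Z)-6-hydroxy-3-[(7-hydroxy-5-methoxy-2,2-dimethylchroman-8-yl)methylidene]benzofuran-2(3H)-one (not isolated; E and Z interconvert under Et3N, the Z isomer lactonises) | O=C1Oc2cc(O)ccc2/C1=C/c1c(O)cc(OC)c2CCC(C)(C)Oc12 | intermediate
8 | 9-(2,4-dihydroxyphenyl)-5-methoxy-2,2-dimethyl-3,4-dihydro-2H,8H-pyrano[2,3-f]chromen-8-one (not isolated; in coumarin numbering a 3-(2,4-dihydroxyphenyl)-7-methoxycoumarin with ring E fused through O at C5 and CH2 at C6) | COc1cc2oc(=O)c(-c3ccc(O)cc3O)cc2c2OC(C)(C)CCc12 | intermediate
9 | CNP0304440.0: 9-hydroxy-3-methoxycoumestan with a 2,2-dimethyl-3,4-dihydro-2H-pyran ring fused through its O at C1 and its CH2 at C2; achiral | COc1cc2oc(=O)c3c4ccc(O)cc4oc3c2c2c1CCC(C)(C)O2 | target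

**Step count**

Total steps: 3. Longest linear sequence: 3 (1 → 2 → 5 → 9).

**Steps most likely to fail, with fallbacks**

Step 3 (highest risk). DDQ may also dehydrogenate the benzylic CH2–CH2 of ring E, or give mixtures with the free phenols. The fallback sets out from 8 and returns at 9. Run the condensation alone (5 + 6, Et3N, EtOH, reflux) and collect 8 by filtration. Then, instead of aiming for one selective dehydrogenation, oxidise exhaustively (DDQ 3.5 equiv, 1,4-dioxane, reflux) so that ring C closes and ring E is dehydrogenated as well, giving the 2H-chromene-fused coumestan F1. Finally hydrogenate only the chromene C=C (H2 1 atm, Pd/C, EtOAc/THF, rt); every other unsaturation is aromatic, so this gives 9.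

Step 2 (medium risk). A second chromanylation at C5, O-alkylation or acid deformylation may lower the yield. The fallback sets out from 2 and returns at 5. Condense 2 with 3-methylbut-2-enal (ethylenediammonium diacetate 10 mol%, xylene, 140 °C). C-alkylation at C3 followed by oxa-6π electrocyclisation gives 7-hydroxy-5-methoxy-2,2-dimethyl-2H-chromene-8-carbaldehyde F2, with the same unambiguous regiochemistry. Then saturate the chromene C=C (H2 1 atm, Pd/C, EtOAc, rt, stopped at 1 equiv uptake so the chelated aldehyde is kept) to reach 5.

Step 1 (lowest risk). AlCl3 may stop at the mono-phenol. The fallback sets out from 1 and returns at 2. Cleave all three ethers (BBr3 4 equiv, CH2Cl2, −78 °C to rt, aqueous work-up) to 2,4,6-trihydroxybenzaldehyde F3. Then methylate only the 4-OH, the one hydroxyl not hydrogen-bonded to the aldehyde and the most acidic (MeI 1.0 equiv, K2CO3 1.0 equiv, acetone, rt), to reach 2.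

**Further compounds**

F1 | step 3 | 9-hydroxy-3-methoxycoumestan with a 2,2-dimethyl-2H-pyran (chromene) ring fused through O at C1 and CH= at C2 (didehydro-9) | COc1cc2oc(=O)c3c4ccc(O)cc4oc3c2c2c1C=CC(C)(C)O2
F2 | step 2 | 7-hydroxy-5-methoxy-2,2-dimethyl-2H-chromene-8-carbaldehyde | COc1cc(O)c(C=O)c2OC(C)(C)C=Cc12
F3 | step 1 | 2,4,6-trihydroxybenzaldehyde | O=Cc1c(O)cc(O)cc1O
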